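If two first-order steps feed one capture, I first ask what stands between them. Here X opened to J, E released Z, J and Z joined to J.Z, and D took a little J as J.D.

    X ⇌ J (K1 = 12, k1 = 0.091 min⁻¹)
    J + Z → J.Z (k2 = 4.0 M⁻¹ min⁻¹)
    J + D → J.D (k3 = 0.46 M⁻¹ min⁻¹)
    E → Z (k4 = 0.057 min⁻¹)

| setting | Sunday's | Thursday's | Monday's |
|---|---|---|---|
| X | 0.20 M | 0.20 M | 0.20 M |
| E | 0.240 M | 0.480 M | 0.960 M |
| D | 0.0100 M | 0.0100 M | 0.0100 M |
| time | 8.0 min | 8.0 min | 8.0 min |

1. which of the two there is more of at the end, Sunday's (J.D / J.Z)
2. which of the two there is more of at the end, Thursday's (J.D / J.Z)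
3. which of the two there is more of at the end, Monday's (J.D / J.Z)
4. how much J.Z is there at the end, in percent of the X charged: Sunday's
5. how much J.Z is there at the end, in percent of the X charged: Thursday's
6. how much J.Z is there at the end, in percent of the X charged: Monday's

My bench rule was the limiting-reagent rule: J.Z equals the smaller of two supplies. The way back, 0.00758 min⁻¹, was slower than the way forward, 0.091 min⁻¹, so I left it out. By my reckoning for 8.0 min, X stood at 0.0966 M and had passed 0.103 M. By the same reckoning, E had released 0.0879 M of Z in Sunday's, 0.176 M in Thursday's and 0.352 M in Monday's. So the rule gave 43.9 % for Sunday's, where Z was the smaller supply, and 51.7 % for the other two.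

Then I computed the correction: the J still standing. If J is used as fast as it is made, k2[J][Z] = k1[X], so [J][Z]/[X] equals κ = k1/k2 = 0.0227 M, the standing constant. Whatever passed and is not yet J.Z is J, and Z is short by the same J.Z, which gives a quadratic in [J]. It gave 0.0553 M for Sunday's, 0.0230 M for Thursday's and 0.00856 M for Monday's. I dropped J.D: in Sunday's, J went to it at 0.00460 min⁻¹, slower than the 0.159 min⁻¹ at which it went to Z. My J.Z was 24.1 % for Sunday's, 40.2 % for Thursday's and 47.4 % for Monday's.

The bench rule stops where the squared gap between the supplies no longer exceeds 4κ[X]. That ratio was 7.07 in Monday's, 0.596 in Thursday's and 0.0275 in Sunday's. So I trusted the rule for Monday's, and not for Thursday's or Sunday's.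

The forecast chose J.Z, J.Z and J.Z, with 23 %, 35 % and 45 %. Its grounds: “more E gives more J.Z with diminishing returns”. My figures stood higher than its in each flask.

The simulation gave J.Z, J.Z and J.Z, with 23.2 %, 36.1 % and 45.7 %, so the forecast held. J.D reached 0.691 %, 0.523 % and 0.336 %.

In Monday's, X fell to 69.8 % by 4.00 min and 48.7 % by 8.00 min while E released Z, and at 3.55 min Z was made 2.88 times faster than it was used. In Monday's, J then fell from 12.4 % at 4.00 min to 5.32 % at 8.00 min. Read at the end, [J][Z]/[X] was 0.0227 M in Sunday's and 0.0284 M in Monday's, against κ of 0.0227 M.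

Read at 15 min, Monday's flask should have passed 0.149 M while E released 0.552 M. With [X] at 0.0511 M, κ gave [J] of 0.00286 M, or 1.43 %, and J.Z of 73.0 %. The simulation gave J at 1.57 % and J.Z at 72.1 %.

The constants are those of an exercise.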